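## Structural features

The target is one cyclohexane ring, numbered C1 to C6, with substituents on five adjacent ring carbons and a single methylene at C2. C1 is quaternary (methyl and vinyl), C3 carries the ester oxygen, C4 a 1-carboxyvinyl arm, C5 a free hydroxyl and C6 a 3-hydroxyprop-1-en-2-yl arm. The ester on C3 is (R)-3,4-dihydroxy-2-methylenebutanoate, which holds the sixth stereocentre. The C1 vinyl group, the C3 oxygen, the C4 arm and the C5 oxygen lie on one face, and the C6 arm and the C1 methyl on the other. With the C5 and C6 substituents equatorial, the C4 arm is therefore axial and flanked by two cis oxygen substituents. Two motifs are fragile in opposite directions. The C4 acrylic acid and the cis C5 hydroxyl form a γ-hydroxy acid that should close to the cis-fused α-methylene lactone under acid. The side chain is a γ-hydroxy ester that should lactonise under base and expel the ring alcohol. C4–H is also epimerisable whenever a carbonyl sits on C3 or on the first arm carbon. The real difficulty is the axial C4 arm, cis to both neighbours and cis-1,4 to the vinyl group on the quaternary C1, together with an endgame that must stay near neutral. The key step uses this cis-1,4 relation: the first vinyl carbon (C7) and the first arm carbon (C8) are joined as the two-carbon bridge of a bicyclo[2.2.2]octene across C1 and C4. Both centres become bridgeheads and the C4 arm is forced axial.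

## Logic of the disconnections

32 ⇒ 31 ⇒ 30 ⇒ 29. Only O–Si bonds, the O–C bond of the tert-butyl ester and the acetonide C–O bonds are cut. The γ-hydroxy acid and the γ-hydroxy ester may exist only at the very end, so the acetonide is removed first under weak acid while the carboxyl is still an ester and O5 is still silylated. The ester is then cleaved with a silyl triflate and all silyl groups with buffered fluoride. For this reason O5 carries a silyl ether instead of an acetal ether, and the carboxyl a tert-butyl ester instead of a fluoride-labile ester. An acetal ether would need acid at the end and a fluoride-labile ester would need basic fluoride. The demand on the forward steps is that no strong acid or base is used after 29.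

29 ⇒ 24 + 28. The C3–O ester bond is cut with inversion at C3. Hydride reduction inside the bicycle gives the C3 epimer, so attaching the acid by SN2 corrects C3 and adds the second chiral fragment in one step. The demand is a displacement at an axial, flanked carbinol carbon with only one free hydroxyl in the molecule.

28 ⇒ 27 ⇒ 26 ⇒ 25. The C=CH2 bond of the acyl unit goes back to a ketone and that to the carbinol of a commercial C4 building block. 25 already holds the only stereocentre of the side chain. The methylenation must be non-basic because the α-alkoxy α-keto ester can epimerise.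

24 ⇒ 23 ⇒ 22 ⇒ 21 ⇒ 20. The C=CH2 bond of the C6 arm goes back to a tertiary/primary 1,2-diol. The alkene must not exist during ozonolysis, and the quaternary carbinol is the bulky element that steers the key step. The arm becomes the symmetrical adduct of 6 with no extra stereocentre. The forward step must form the five-membered thiocarbonate beside a second primary hydroxyl and leave the C3 hydroxyl alone.

20 ⇒ 19 ⇒ 18. The two C=CH2 bonds (vinyl on C1, acrylate on C4) go back to carbonyls, and the two carbonyl carbons are rejoined as the C7=C8 double bond. This is possible only because the two arms are cis-1,4. C1 and C4 become bridgeheads of a rigid bicycle. The forward steps are ozonolysis of an electron-poor alkene and a non-basic double methylenation.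

18 ⇒ 17 ⇒ 16. The C3–H bond is removed (ketone) and the ketone is written as its enol silane. The bridgehead position protects the β-silyloxy ketone from enolisation. The reduction must be face-selective; it gives the C3 epimer, which is corrected later.

16 ⇒ 15 ⇒ 14 + 13 (key step). The bonds C1–C7 and C4–C8 are cut. A cyclohexadiene with two stereocentres and a two-carbon dienophile remain. The forward step must control regiochemistry (nitro group), face (C6 carbinol) and the loss of nitrous acid.

13 ⇒ 12 ⇒ 11. The C–N bond is cut; the dienophile comes from a commercial acrylate by iodonitration and loss of HI.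

14 ⇒ 10 ⇒ 9 ⇒ 8. The O–Si bond of the enol silane is cut, then the carbonyl is moved back across the allyl unit and the C1–CH3 bond is cut. This returns to a simple enone whose α′-position is C6. Kinetic deprotonation must occur next to a β-silyloxy group without elimination.

8 ⇒ 7 ⇒ 5 + 6. The bond from C6 to the carbinol carbon is cut (aldol). The whole C6 arm comes from a symmetrical commercial ketone. The aldolate must be trapped before it reverts, and the addition must be trans to the C5 silyloxy group.

5 ⇒ 4 ⇒ 3 ⇒ 2 ⇒ 1. The enone goes back to an all-cis triol through a β-acetoxy ketone, a monoacetate and a meso diol. The single stereocentre of 5 comes from an enzymatic desymmetrisation.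

## Other disconnections considered

Alternative 1: The C5–C6 ring bond is cut, giving the open-chain aldehyde A1. In A1, C5 is the aldehyde carbon, C6 is the CH of a 2-methylprop-1-enyl group, and C1, C3 and C4 are already defined. The forward step is a Me2AlCl-promoted intramolecular carbonyl-ene reaction through a chair transition state. It closes the ring to cyclohexanol A2 and makes the C5 hydroxyl and a C6 isopropenyl group trans to each other.
- In its favour: A2 would hold all five ring centres, including the C3 oxygen in the correct configuration, so no inversion at C3 and no bridge cleavage are needed. On these two points it is better than the chosen plan.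
- In its favour: the chair with the C4 arm axial should be preferred, because the other chair puts the vinyl group and the C3 silyloxy group syn-diaxial.
- Against it: A1 needs an all-carbon quaternary stereocentre made enantioselectively in an open chain, plus two further centres.
- Against it: its aldehyde α-carbon (C4) can epimerise and its β-silyloxy group can eliminate under the Lewis acid.
- Against it: after A2 the acetate arm must be α-methylenated and one methyl of the isopropenyl group hydroxylated selectively among several allylic positions.
- Comparison: the mechanism is a concerted closure under substrate control, as in the chosen plan. Step economy should be about equal, since what is saved after the key step is spent on A1. The chosen plan is safer for C1 and C4, which it sets by construction.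

Alternative 2: The bond from C6 to its arm and the C5–O bond are cut on the flat, prochiral dienone A3. The forward step is a conjugate addition of the alkenyl Grignard reagent A4, catalysed by CuBr·SMe2 with a chiral diphosphine, to one enone arm anti to the silyloxymethyl group. The magnesium enolate is then hydroxylated in the same flask with MoO5·pyridine·HMPA to give hydroxy enone A5.
- In its favour: three centres (C1, C5, C6) come from an achiral precursor in one flask under catalyst control. The route to A5 is far shorter than the route to 16, and the enantiocontrol is at least equal to the enzymatic desymmetrisation used here.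
- Against it: the β-carbon attacked is next to a quaternary centre, and alkenyl Grignard reagents are demanding partners in this catalysis.
- Against it: the choice of enone arm and of face must both be right.
- Against it: A5 still lacks C3–O and the C4 arm, and the C4 arm must be installed axial and cis to both oxygens on a ketone carbon, the hardest centre of the target. The silyloxymethyl group also needs three more steps to become vinyl.
- Comparison: the alternative is better up to its key product. The chosen plan is better afterwards, because its bicycle fixes C4, so its overall step count should be lower.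

Alternative 3: The bonds C3–C4 and C4–C5 are cut, giving dialdehyde A6 and 1,1-dimethoxy-3-nitropropane A7. The forward step is a base-mediated double Henry reaction that closes the ring as the nitro diol A8.
- In its favour: the closure is convergent and reversible, so both carbinols should settle equatorial and cis. The C3 oxygen then comes out right without inversion, which is better than the chosen plan.
- Against it: C4 becomes a quaternary nitro carbon. Replacing the nitro group by hydrogen with Bu3SnH goes through a planar radical, which should take hydrogen from the open face and leave the arm equatorial, the wrong epimer.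
- Against it: the two hydroxyls of A8 are nearly equivalent and must be told apart for the C3 acylation.
- Against it: A6 has an epimerisable centre next to an aldehyde and the quaternary C1, and needs its own asymmetric synthesis.
- Against it: the acetal arm needs three steps to become the acrylic acid.
- Comparison: step count should be similar or slightly lower. Thermodynamic control in the alternative contrasts with kinetic, geometric control in the chosen plan. The open question at C4 decides against it.

Key step: step 9

Assumption: the lipase acylates the R-configured carbinol of 2 (the one whose larger ring arm carries the silyloxy group) and gives 3 as drawn; an enzyme of opposite preference would be used in the hydrolytic mode to reach the same 3.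

Remark: ring numbering C1–C6 of the target is used for all intermediates (it coincides with the systematic numbering of 5, 8, 9 and 14); C7 is the bridge carbon on C1 and C8 the ester-bearing bridge carbon on C4.

Remark: the configurations of diene 14 and cycloadduct 16 at C5 and C6 (C5–O syn, C6 arm anti to the new bridge) agree with the target and need no correction; relative to a methoxymethyl ether and a 2-(trimethylsilyl)ethyl ester, O5 is a tert-butyldimethylsilyl ether and the ester is tert-butyl, for the reasons given above.

## Steps

Step 1
Reactants: 1 cis,cis-cyclohexane-1,3,5-triol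
Product: 2 all-cis-5-(tert-butyldimethylsilyloxy)cyclohexane-1,3-diol (meso)
Conditions: tBuMe2SiCl (1 equiv), imidazole, DMF, 0 °C → rt
Reagents that add atoms: tert-butyldimethylsilyl chloride, CC(C)(C)[Si](C)(C)Cl
Why: Statistical monosilylation of three equivalent hydroxyls; the mono-ether should be separable and the rest recyclable. No stereocentre is created because 2 is meso.

Step 2
Reactants: 2
Product: 3 (1R,3S,5S)-3-(tert-butyldimethylsilyloxy)-5-hydroxycyclohexyl acetate
Conditions: immobilised Candida antarctica lipase B, vinyl acetate, tBuOMe, 30 °C
Reagents that add atoms: vinyl acetate, C=COC(C)=O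
Why: Lipase-catalysed irreversible transesterification desymmetrises the meso 1,3-diol. The enzyme distinguishes the two enantiotopic carbinols and so fixes the carbon that becomes C5 of the target.

Step 3
Reactants: 3
Product: 5 (R)-5-(tert-butyldimethylsilyloxy)cyclohex-2-en-1-one, via β-acetoxy ketone 4 (not isolated)
Conditions: Dess–Martin periodinane, CH2Cl2, 0 °C → rt; then Et3N, 0 °C → rt
Reagents that add atoms: none
Why: Dess–Martin oxidation gives a β-acetoxy ketone that loses acetic acid by E1cB with a mild amine base. Et3N should be too weak to eliminate the silyloxy group as well, and the stereocentre is not touched.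

Step 4
Reactants: 5; 6 2,2-dimethyl-1,3-dioxan-5-one
Product: 8 (5R,6R)-5-(tert-butyldimethylsilyloxy)-6-[2,2-dimethyl-5-(trimethylsilyloxy)-1,3-dioxan-5-yl]cyclohex-2-en-1-one, via lithium aldolate 7 (not isolated)
Conditions: LiN(iPr)2, THF, −78 °C; 6, −78 °C; then Me3SiOTf, −78 → −40 °C
Reagents that add atoms: trimethylsilyl trifluoromethanesulfonate, C[Si](C)(C)OS(=O)(=O)C(F)(F)F
Why: Kinetic α′-deprotonation at C6 and aldol addition to the electrophilic ketone anti to the neighbouring C5 silyloxy group should give the trans-5,6 product. The silyl triflate captures the tertiary aldolate at −78 °C before retro-aldol can occur.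

Step 5
Reactants: 8
Product: 9 trans-5-(tert-butyldimethylsilyloxy)-6-[2,2-dimethyl-5-(trimethylsilyloxy)-1,3-dioxan-5-yl]-1-methylcyclohex-2-en-1-ol (C1 epimers)
Conditions: MeLi, CeCl3, THF, −78 °C
Reagents that add atoms: methyllithium, [Li]C
Why: 1,2-Addition of an organocerium reagent, whose low basicity avoids enolisation at C6 and β-elimination. The new carbinol centre is erased in step 6, so its configuration does not matter.

Step 6
Reactants: 9
Product: 10 (4R,5R)-5-(tert-butyldimethylsilyloxy)-4-[2,2-dimethyl-5-(trimethylsilyloxy)-1,3-dioxan-5-yl]-3-methylcyclohex-2-en-1-one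
Conditions: [C5H5NH][CrO3Cl], NaOAc, 4 Å molecular sieves, CH2Cl2, rt
Reagents that add atoms: pyridinium chlorochromate, [O-][Cr](=O)(=O)Cl.c1cc[nH+]cc1
Why: Babler–Dauben oxidative transposition: the chromate ester of the tertiary allylic alcohol shifts by a [3,3] process and is oxidised by hexavalent chromium. This moves the carbonyl from C1 to C3 and leaves the methyl on the future quaternary C1; the buffer protects the acetonide and the silyl ethers.

Step 7
Reactants: 11 tert-butyl acrylate
Product: 13 tert-butyl (E)-3-nitroacrylate, via iodo nitro ester 12 (not isolated)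
Conditions: N2O4, I2, Et2O, 0 °C; then NaOAc, Et2O, 0 °C → rt
Reagents that add atoms: dinitrogen tetroxide, O=[N+]([O-])[N+](=O)[O-]
Why: Iodonitration of the acrylate by nitryl iodide formed in the flask, then acetate-induced loss of HI, is the standard route to 3-nitroacrylates and should give the E alkene.

Step 8
Reactants: 10
Product: 14 (5R,6R)-5-(tert-butyldimethylsilyloxy)-6-[2,2-dimethyl-5-(trimethylsilyloxy)-1,3-dioxan-5-yl]-1-methyl-3-(trimethylsilyloxy)cyclohexa-1,3-diene
Conditions: LiN(iPr)2, Me3SiCl, THF, −78 °C; Et3N, pentane, filtration
Reagents that add atoms: chlorotrimethylsilane, C[Si](C)(C)Cl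
Why: Kinetic α′-deprotonation at the C4 methylene with internal silyl quench gives the cross-conjugated 2-silyloxy-1,3-diene. Low temperature and immediate silylation suppress γ-deprotonation and β-elimination of the C5 silyloxy group; the silylated carbinol cannot undergo vinylogous retro-aldol.

Step 9
Reactants: 14; 13
Product: 16 tert-butyl ester of the bicyclo[2.2.2]octa-2,5-diene in which the C7=C8 enoate bridge joins C1 to C4 (C3 trimethylsilyl enol ether), via nitro cycloadduct 15 (not isolated)
Conditions: toluene, −20 °C → rt; then DBU, 0 °C → rt
Reagents that add atoms: none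
Why: The electron-rich 2-silyloxy diene and the doubly activated nitroalkene combine in a normal-demand, asynchronous [4+2] cycloaddition in which the bond from the enol ether terminus C4 to the ester-bearing carbon C8 runs ahead of the bond from the methyl-bearing terminus C1 to the nitro-bearing carbon C7. The closest known reaction type is the Diels–Alder addition of 2-silyloxycyclohexa-1,3-dienes to nitroalkenes and acrylates giving bicyclo[2.2.2]octenone enol ethers, together with the use of β-nitroacrylates as propiolate equivalents of reversed regiochemistry. The new six-membered ring (C1, C2, C3, C4, C8, C7) closes suprafacially on both partners, both σ bonds going to one face of the diene, so the bicycle arises in one step. The two new stereocentres C1 and C4 are bridgeheads fixed by the face of attack alone; that face is dictated by the pseudoaxial quaternary carbinol on C6, which is gauche to C1 and syn-axial to C4 on the lower face, so the dienophile should add on the face of the C5 silyloxy group, where only the oxygen atom is close to it. Regiochemistry follows from the nitro group, which makes the ester-bearing carbon the electrophilic end, and from the C3 silyloxy and C1 methyl groups, which both raise the coefficient at C4. DBU then removes the proton α to the ester on C8 and nitrite leaves (E1cB); C1 is quaternary, so only this proton is available and the C7=C8 enoate forms whatever the endo/exo composition of 15. The step needs face selectivity (from the C6 carbinol), regioselectivity (from the nitro group) and survival of the enol silane (aprotic medium, non-nucleophilic base).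

Step 10
Reactants: 16
Product: 18 bicyclo[2.2.2]octenol whose C3 hydroxyl is anti to the enoate bridge, via bicyclic ketone 17 (not isolated)
Conditions: AcOH (cat.), MeOH–THF, 0 °C; then CeCl3·7H2O, NaBH4, −40 °C
Reagents that add atoms: none
Why: Mild acid methanolysis cleaves only the enol silane, and the bridgehead α-carbon cannot enolise, so the β-silyloxy ketone neither epimerises nor eliminates. Luche reduction should deliver hydride from the open face beside the C7=C8 bridge, because the other face is screened by the C5–C6 bridge and the C6 carbinol. The hydroxyl therefore ends anti to the enoate bridge, the C3 epimer of the target, which cannot lactonise onto the C4 ester and is inverted in step 19.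

Step 11
Reactants: 18
Product: 19 C1-formyl C4-(tert-butoxyoxalyl) cyclohexanol (aldehyde and α-keto ester on the same face)
Conditions: O3, CH2Cl2, −78 °C; then PPh3, −78 °C → rt
Reagents that add atoms: ozone, [O-][O+]=O
Why: Ozonolysis of the only C=C bond in the molecule; ring strain should offset the electron poverty of the enoate. Reductive work-up leaves C7 as the aldehyde on C1 and C8 as the ketone of an α-keto ester on C4.

Step 12
Reactants: 19
Product: 20 C1-vinyl C4-(1-tert-butoxycarbonylvinyl) cyclohexanol
Conditions: Zn, CH2Br2, TiCl4, THF–CH2Cl2, 0 °C → rt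
Reagents that add atoms: dibromomethane, BrCBr
Why: Lombardo methylenation converts aldehyde and ketone carbonyls but not esters. It is non-basic, so the now enolisable C4 centre (axial arm, two β-oxygens) should be neither epimerised nor eliminated.

Step 13
Reactants: 20
Product: 21 tetraol (C3–OH and the 1,2,3-triol of the C6 arm free)
Conditions: PPTS, MeOH, rt
Reagents that add atoms: none
Why: Acid-catalysed transketalisation to methanol removes the 1,3-dioxane acetonide and the tertiary trimethylsilyl ether together. The hindered secondary tert-butyldimethylsilyl ether and the tert-butyl ester should be stable to PPTS.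

Step 14
Reactants: 21
Product: 23 1,3-dioxolane-2-thione of the C6 arm bearing a silyloxymethyl group (epimers at the spiro carbon), via hydroxy thiocarbonate 22 (not isolated)
Conditions: 1,1'-thiocarbonyldiimidazole, THF, rt → 45 °C; then tBuMe2SiCl, rt
Reagents that add atoms: 1,1'-thiocarbonyldiimidazole, S=C(n1ccnc1)n1ccnc1; tert-butyldimethylsilyl chloride, CC(C)(C)[Si](C)(C)Cl
Why: A primary hydroxyl is thiocarbonylated and should close onto the tertiary hydroxyl to the five-membered cyclic thiocarbonate, which is favoured over the six-membered isomer. The imidazole set free then serves as base for silylation of the remaining primary hydroxyl, while the hindered axial C3 hydroxyl stays free.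

Step 15
Reactants: 23
Product: 24 C6-(3-silyloxyprop-1-en-2-yl) cyclohexanol (C3–OH free)
Conditions: 1,3-dimethyl-2-phenyl-1,3,2-diazaphospholidine, THF, 40 °C
Reagents that add atoms: none
Why: Corey–Winter olefination: the phosphorus reagent removes sulfur, and the resulting carbene loses CO2 to give the 1,1-disubstituted alkene at 40 °C. No stereocentre is created, and both epimers of 23 converge.

Step 16
Reactants: 25 methyl 3,4-O-isopropylidene-L-threonate
Product: 26 methyl 2-[(4S)-2,2-dimethyl-1,3-dioxolan-4-yl]-2-oxoacetate
Conditions: Dess–Martin periodinane, CH2Cl2, 0 °C → rt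
Reagents that add atoms: none
Why: Dess–Martin oxidation of the α-hydroxy ester under near-neutral conditions; the neighbouring dioxolane stereocentre should not enolise.

Step 17
Reactants: 26
Product: 27 methyl 2-[(4R)-2,2-dimethyl-1,3-dioxolan-4-yl]prop-2-enoate
Conditions: Zn, CH2Br2, TiCl4, THF–CH2Cl2, 0 °C → rt
Reagents that add atoms: dibromomethane, BrCBr
Why: Non-basic Lombardo methylenation of the ketone carbonyl (ester untouched) avoids epimerisation of the α-alkoxy centre. The descriptor changes from S to R only because the substituent priorities change.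

Step 18
Reactants: 27
Product: 28 2-[(4R)-2,2-dimethyl-1,3-dioxolan-4-yl]prop-2-enoic acid
Conditions: LiOH, THF–H2O, 0 °C; then 1 M HCl to pH 4, 0 °C
Reagents that add atoms: lithium hydroxide, [Li+].[OH-]
Why: Saponification of the methyl ester at 0 °C; cold acidification to pH 4 should keep the acetonide.

Step 19
Reactants: 24; 28
Product: 29 fully protected C3 ester (C3–O now cis to the C4 arm)
Conditions: PPh3, iPrO2CN=NCO2iPr, toluene, 0 °C → rt
Reagents that add atoms: none
Why: Mitsunobu esterification: the axial C3 hydroxyl, the only free one, is activated as its oxyphosphonium ion and displaced by the carboxylate of 28 with inversion (SN2). This gives the equatorial C3 ester cis to the C4 arm; relief of the syn-axial contact between the C3 oxygen and the C1 methyl helps.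

Step 20
Reactants: 29
Product: 30 triol tert-butyl ester (side-chain diol and arm hydroxyl free, O5 still silylated)
Conditions: AcOH–H2O (4:1), rt → 35 °C
Reagents that add atoms: none
Why: Aqueous acetic acid hydrolyses the terminal acetonide and the primary allylic silyl ether. The carboxyl is still a tert-butyl ester and O5 is still silylated, so the ring cannot lactonise, and the side-chain γ-hydroxy ester should be stable in weak acid.

Step 21
Reactants: 30
Product: 32 CNP0348657.1 (target), via persilylated silyl ester 31 (not isolated)
Conditions: Me3SiOTf, 2,6-lutidine, CH2Cl2, 0 °C → rt; then HF·pyridine, pyridine, THF, 0 °C → rt; pH 6.5 phosphate buffer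
Reagents that add atoms: none
Why: The silyl triflate with a hindered pyridine base silylates the free hydroxyls and converts the tert-butyl ester into a trimethylsilyl ester by loss of isobutene, with neither free acid nor free base present. Buffered HF·pyridine then removes all silyl groups at about pH 5–6, where the carboxylate should not close onto the C5 hydroxyl and the dihydroxybutenoate should not expel the ring alcohol.

## Compound list

1 | cis,cis-cyclohexane-1,3,5-triol | O[C@H]1C[C@@H](O)C[C@@H](O)C1 | starting material
2 | all-cis-5-(tert-butyldimethylsilyloxy)cyclohexane-1,3-diol (meso) | O[C@H]1C[C@@H](O)C[C@@H](O[Si](C)(C)C(C)(C)C)C1 | intermediate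
3 | (1R,3S,5S)-3-(tert-butyldimethylsilyloxy)-5-hydroxycyclohexyl acetate | O[C@H]1C[C@@H](OC(C)=O)C[C@@H](O[Si](C)(C)C(C)(C)C)C1 | intermediate
4 | (1S,3R)-3-(tert-butyldimethylsilyloxy)-5-oxocyclohexyl acetate | O=C1C[C@@H](OC(C)=O)C[C@@H](O[Si](C)(C)C(C)(C)C)C1 | intermediate
5 | (R)-5-(tert-butyldimethylsilyloxy)cyclohex-2-en-1-one | O=C1C=CC[C@@H](O[Si](C)(C)C(C)(C)C)C1 | intermediate
6 | 2,2-dimethyl-1,3-dioxan-5-one | CC1(C)OCC(=O)CO1 | starting material
7 | lithium alkoxide of the aldol adduct of 5 and 6 (5R,6R; arm trans to the silyloxy group) | O=C1C=CC[C@@H](O[Si](C)(C)C(C)(C)C)[C@@H]1C1(O[Li])COC(C)(C)OC1 | intermediate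
8 | (5R,6R)-5-(tert-butyldimethylsilyloxy)-6-[2,2-dimethyl-5-(trimethylsilyloxy)-1,3-dioxan-5-yl]cyclohex-2-en-1-one | O=C1C=CC[C@@H](O[Si](C)(C)C(C)(C)C)[C@@H]1C1(O[Si](C)(C)C)COC(C)(C)OC1 | intermediate
9 | trans-5-(tert-butyldimethylsilyloxy)-6-[2,2-dimethyl-5-(trimethylsilyloxy)-1,3-dioxan-5-yl]-1-methylcyclohex-2-en-1-ol (C5, C6 as in 8; C1 epimers) | CC1(O)C=CC[C@@H](O[Si](C)(C)C(C)(C)C)[C@@H]1C1(O[Si](C)(C)C)COC(C)(C)OC1 | intermediate
10 | (4R,5R)-5-(tert-butyldimethylsilyloxy)-4-[2,2-dimethyl-5-(trimethylsilyloxy)-1,3-dioxan-5-yl]-3-methylcyclohex-2-en-1-one | CC1=CC(=O)C[C@@H](O[Si](C)(C)C(C)(C)C)[C@@H]1C1(O[Si](C)(C)C)COC(C)(C)OC1 | intermediate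
11 | tert-butyl acrylate | C=CC(=O)OC(C)(C)C | starting material
12 | tert-butyl 2-iodo-3-nitropropanoate (racemic) | CC(C)(C)OC(=O)C(I)C[N+](=O)[O-] | intermediate
13 | tert-butyl (E)-3-nitroacrylate | CC(C)(C)OC(=O)/C=C/[N+](=O)[O-] | intermediate
14 | (5R,6R)-5-(tert-butyldimethylsilyloxy)-6-[2,2-dimethyl-5-(trimethylsilyloxy)-1,3-dioxan-5-yl]-1-methyl-3-(trimethylsilyloxy)cyclohexa-1,3-diene | CC1=CC(O[Si](C)(C)C)=C[C@@H](O[Si](C)(C)C(C)(C)C)[C@@H]1C1(O[Si](C)(C)C)COC(C)(C)OC1 | intermediate
15 | nitro cycloadduct: bicyclo[2.2.2]oct-2-ene with NO2 on C7 and CO2tBu on C8 (mixture at C7/C8), C5–O syn and C6 arm anti to the new bridge | [O-][N+](=O)C2[C@@]1(C)C=C(O[Si](C)(C)C)[C@@H](C2C(=O)OC(C)(C)C)[C@@H](O[Si](C)(C)C(C)(C)C)[C@@H]1C1(O[Si](C)(C)C)COC(C)(C)OC1 | intermediate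
16 | bicyclo[2.2.2]octa-2,5-diene: C7=C8(CO2tBu) bridge from C1 (methyl) to C4, C3 trimethylsilyl enol ether, C5–OSitBuMe2 syn and C6 dioxanyl carbinol anti to the enoate bridge | C=2[C@@]1(C)C=C(O[Si](C)(C)C)[C@@H](C=2C(=O)OC(C)(C)C)[C@@H](O[Si](C)(C)C(C)(C)C)[C@@H]1C1(O[Si](C)(C)C)COC(C)(C)OC1 | intermediate
17 | bicyclo[2.2.2]oct-7-en-3-one corresponding to 16 (C3 ketone) | C=2[C@@]1(C)CC(=O)[C@@H](C=2C(=O)OC(C)(C)C)[C@@H](O[Si](C)(C)C(C)(C)C)[C@@H]1C1(O[Si](C)(C)C)COC(C)(C)OC1 | intermediate
18 | bicyclic alcohol: C3–OH anti to the enoate bridge (syn to the C5–C6 bridge) | C=2[C@@]1(C)C[C@H](O)[C@@H](C=2C(=O)OC(C)(C)C)[C@@H](O[Si](C)(C)C(C)(C)C)[C@@H]1C1(O[Si](C)(C)C)COC(C)(C)OC1 | intermediate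
19 | cyclohexanol with C1 formyl (cis to the C4 arm), C4 tert-butoxyoxalyl, C3–OH trans to the C4 arm, C5–OSitBuMe2 cis to it, C6 dioxanyl carbinol trans to it | O=C[C@@]1(C)C[C@H](O)[C@@H](C(=O)C(=O)OC(C)(C)C)[C@@H](O[Si](C)(C)C(C)(C)C)[C@@H]1C1(O[Si](C)(C)C)COC(C)(C)OC1 | intermediate
20 | as 19 with C1 vinyl and C4 1-(tert-butoxycarbonyl)vinyl | C=C[C@@]1(C)C[C@H](O)[C@@H](C(=C)C(=O)OC(C)(C)C)[C@@H](O[Si](C)(C)C(C)(C)C)[C@@H]1C1(O[Si](C)(C)C)COC(C)(C)OC1 | intermediate
21 | tetraol: as 20 with the C6 arm as 1,2,3-trihydroxypropan-2-yl | C=C[C@@]1(C)C[C@H](O)[C@@H](C(=C)C(=O)OC(C)(C)C)[C@@H](O[Si](C)(C)C(C)(C)C)[C@@H]1C(O)(CO)CO | intermediate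
22 | as 21 with the C6 arm as 4-(hydroxymethyl)-2-thioxo-1,3-dioxolan-4-yl (epimers at the spiro carbon) | C=C[C@@]1(C)C[C@H](O)[C@@H](C(=C)C(=O)OC(C)(C)C)[C@@H](O[Si](C)(C)C(C)(C)C)[C@@H]1C1(CO)COC(=S)O1 | intermediate
23 | as 22 with the hydroxymethyl group as its tert-butyldimethylsilyl ether | C=C[C@@]1(C)C[C@H](O)[C@@H](C(=C)C(=O)OC(C)(C)C)[C@@H](O[Si](C)(C)C(C)(C)C)[C@@H]1C1(CO[Si](C)(C)C(C)(C)C)COC(=S)O1 | intermediate
24 | cyclohexanol with C6 3-(tert-butyldimethylsilyloxy)prop-1-en-2-yl, C3–OH free (C3 epimer of the target), other centres as in the target | C=C[C@@]1(C)C[C@H](O)[C@@H](C(=C)C(=O)OC(C)(C)C)[C@@H](O[Si](C)(C)C(C)(C)C)[C@@H]1C(=C)CO[Si](C)(C)C(C)(C)C | intermediate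
25 | methyl 3,4-O-isopropylidene-L-threonate, methyl (2R)-2-[(4S)-2,2-dimethyl-1,3-dioxolan-4-yl]-2-hydroxyacetate | COC(=O)[C@H](O)[C@@H]1COC(C)(C)O1 | starting material
26 | methyl 2-[(4S)-2,2-dimethyl-1,3-dioxolan-4-yl]-2-oxoacetate | COC(=O)C(=O)[C@@H]1COC(C)(C)O1 | intermediate
27 | methyl 2-[(4R)-2,2-dimethyl-1,3-dioxolan-4-yl]prop-2-enoate | C=C(C(=O)OC)[C@@H]1COC(C)(C)O1 | intermediate
28 | 2-[(4R)-2,2-dimethyl-1,3-dioxolan-4-yl]prop-2-enoic acid | C=C(C(=O)O)[C@@H]1COC(C)(C)O1 | intermediate
29 | protected target: C3 ester of 28 (all ring centres as in the target), tert-butyl ester, O5 and arm oxygen as tert-butyldimethylsilyl ethers, side-chain acetonide | C=C[C@@]1(C)C[C@@H](OC(=O)C(=C)[C@@H]2COC(C)(C)O2)[C@@H](C(=C)C(=O)OC(C)(C)C)[C@@H](O[Si](C)(C)C(C)(C)C)[C@@H]1C(=C)CO[Si](C)(C)C(C)(C)C | intermediate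
30 | tert-butyl ester of the target with O5 as tert-butyldimethylsilyl ether | C=C[C@@]1(C)C[C@@H](OC(=O)C(=C)[C@@H](O)CO)[C@@H](C(=C)C(=O)OC(C)(C)C)[C@@H](O[Si](C)(C)C(C)(C)C)[C@@H]1C(=C)CO | intermediate
31 | trimethylsilyl ester of the target with three trimethylsilyl ethers and O5 as tert-butyldimethylsilyl ether | C=C[C@@]1(C)C[C@@H](OC(=O)C(=C)[C@@H](O[Si](C)(C)C)CO[Si](C)(C)C)[C@@H](C(=C)C(=O)O[Si](C)(C)C)[C@@H](O[Si](C)(C)C(C)(C)C)[C@@H]1C(=C)CO[Si](C)(C)C | intermediate
32 | CNP0348657.1, 2-[(1S,2S,3S,4R,6R)-6-{[(3R)-3,4-dihydroxy-2-methylidenebutanoyl]oxy}-4-ethenyl-2-hydroxy-3-(3-hydroxyprop-1-en-2-yl)-4-methylcyclohexyl]prop-2-enoic acid | C=C[C@@]1(C)C[C@@H](OC(=O)C(=C)[C@@H](O)CO)[C@@H](C(=C)C(=O)O)[C@@H](O)[C@@H]1C(=C)CO | target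

## Step count and least certain steps

Total: 21 steps. Longest linear sequence: 17 steps (steps 1–6, 8–15 and 19–21, from 1). Side branches: step 7 (dienophile) and steps 16–18 (acid 28).

Step 9 (key step). The most likely failure is addition on the wrong diene face, or a stall after the first bond because the C1 terminus is trisubstituted and next to the quaternary carbinol; the enol silane would then hydrolyse and return 10. The fallback sets out from 10. Its cross-conjugated lithium dienolate (LiN(iPr)2, THF, −78 °C) is treated with 13 in an anionic double Michael sequence. The α′-carbon (C4) adds to the nitroalkene and the nitronate closes onto the methyl-bearing β-carbon (C1). The same C6 carbinol screens the lower face. This should give the bicyclic nitro ketone F1, from which DBU removes nitrous acid to give 17, where the route is rejoined for the reduction of step 10.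

Step 19. The displacement at the axial C3 carbinol may give way to elimination toward C2 (an anti-periplanar axial hydrogen is present) or to participation of the neighbouring C4 ester carbonyl with loss of isobutene. The oxyphosphonium ion may also fail to form at the hindered hydroxyl. The fallback sets out from 24 and avoids SN2. Dess–Martin oxidation gives the C3 ketone F2, kept cold and neutral because its C4–H is acidic. NaBH4/CeCl3 at −78 °C should deliver hydride axially and give the equatorial C3 alcohol F3, which is also the more stable epimer. Yamaguchi esterification (2,4,6-trichlorobenzoyl chloride, Et3N, DMAP) with 28 then acylates with retention and returns to the route at 29.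

Step 12. Methylenation of the hindered α-keto ester may be incomplete, or the Lewis-acidic titanium reagent may strip the acetonide and the trimethylsilyl ether, or the C4 centre may epimerise if the reaction is slow. The fallback sets out from 19. Double addition of Me3SiCH2MgCl/CeCl3 to the aldehyde and the ketone gives the bis(β-hydroxysilane) F4. Peterson elimination with KH in THF then forms both C=CH2 bonds and returns to the route at 20.

Step 14. Ring closure may go to the six-membered thiocarbonate across the two primary hydroxyls, or the C3 hydroxyl may be thiocarbonylated. The fallback sets out from 21. One primary hydroxyl is silylated first with one equivalent of tBuMe2SiCl (statistical), giving the mono-silyl ether F5. Only the tertiary/primary 1,2-diol of F5 can form a cyclic thiocarbonate, and 1,1'-thiocarbonyldiimidazole then gives 23.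

Step 21. The hindered C5 silyl ether needs a long fluoride treatment, during which the liberated acid may lactonise onto the C5 hydroxyl; cleavage of the tert-butyl ester may also be incomplete. The fallback sets out from 29 and changes the order of unveiling. Aqueous HF in MeCN removes the acetonide and both tert-butyldimethylsilyl ethers while the carboxyl is still a tert-butyl ester, giving the tetraol ester F6. Me3SiOTf/2,6-lutidine then gives the persilylated trimethylsilyl ester F7. Its trimethylsilyl groups should fall within minutes in buffered HF·pyridine at 0 °C, so the free hydroxy acid 32 is exposed only briefly.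

Step 4. The enolisable ketone 6 may transfer a proton to the enolate, or the aldolate may revert before it is silylated. The fallback sets out from 5. The kinetic trimethylsilyl dienol ether F8 (LiN(iPr)2, Me3SiCl) undergoes a Mukaiyama aldol addition to 6 with BF3·OEt2 at −78 °C, giving the free aldol F9. N-(Trimethylsilyl)imidazole then silylates the tertiary hydroxyl and returns to the route at 8.

## Further compounds

F1 | step 9 | bicyclic nitro ketone (C3 ketone, NO2 on C7, CO2tBu on C8, mixture at C7/C8) | [O-][N+](=O)C2[C@@]1(C)CC(=O)[C@@H](C2C(=O)OC(C)(C)C)[C@@H](O[Si](C)(C)C(C)(C)C)[C@@H]1C1(O[Si](C)(C)C)COC(C)(C)OC1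
F2 | step 19 | C3 ketone derived from 24 | C=C[C@@]1(C)CC(=O)[C@@H](C(=C)C(=O)OC(C)(C)C)[C@@H](O[Si](C)(C)C(C)(C)C)[C@@H]1C(=C)CO[Si](C)(C)C(C)(C)C
F3 | step 19 | C3 epimer of 24 (equatorial hydroxyl cis to the C4 arm) | C=C[C@@]1(C)C[C@@H](O)[C@@H](C(=C)C(=O)OC(C)(C)C)[C@@H](O[Si](C)(C)C(C)(C)C)[C@@H]1C(=C)CO[Si](C)(C)C(C)(C)C
F4 | step 12 | bis(β-hydroxysilane) from 19 (new carbinol centres undefined) | C[Si](C)(C)CC(O)[C@@]1(C)C[C@H](O)[C@@H](C(O)(C[Si](C)(C)C)C(=O)OC(C)(C)C)[C@@H](O[Si](C)(C)C(C)(C)C)[C@@H]1C1(O[Si](C)(C)C)COC(C)(C)OC1
F5 | step 14 | mono-tert-butyldimethylsilyl ether of 21 at one primary hydroxyl (epimers at the carbinol carbon) | C=C[C@@]1(C)C[C@H](O)[C@@H](C(=C)C(=O)OC(C)(C)C)[C@@H](O[Si](C)(C)C(C)(C)C)[C@@H]1C(O)(CO)CO[Si](C)(C)C(C)(C)C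
F6 | step 21 | tert-butyl ester of the target (all hydroxyls free) | C=C[C@@]1(C)C[C@@H](OC(=O)C(=C)[C@@H](O)CO)[C@@H](C(=C)C(=O)OC(C)(C)C)[C@@H](O)[C@@H]1C(=C)CO
F7 | step 21 | trimethylsilyl ester of the target with four trimethylsilyl ethers | C=C[C@@]1(C)C[C@@H](OC(=O)C(=C)[C@@H](O[Si](C)(C)C)CO[Si](C)(C)C)[C@@H](C(=C)C(=O)O[Si](C)(C)C)[C@@H](O[Si](C)(C)C)[C@@H]1C(=C)CO[Si](C)(C)C
F8 | step 4 | (R)-5-(tert-butyldimethylsilyloxy)-1-(trimethylsilyloxy)cyclohexa-1,3-diene, kinetic dienol ether of 5 | C[Si](C)(C)OC1=C[C@H](O[Si](C)(C)C(C)(C)C)CC=C1
F9 | step 4 | (5R,6R)-5-(tert-butyldimethylsilyloxy)-6-(5-hydroxy-2,2-dimethyl-1,3-dioxan-5-yl)cyclohex-2-en-1-one | O=C1C=CC[C@@H](O[Si](C)(C)C(C)(C)C)[C@@H]1C1(O)COC(C)(C)OC1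
A1 | alternative 1 | tert-butyl 4-(tert-butyldimethylsilyloxy)-3-formyl-6,8-dimethyl-6-vinylnon-7-enoate (C1, C3, C4 of the target defined) | C=C[C@@](C=C(C)C)(C)C[C@@H](O[Si](C)(C)C(C)(C)C)[C@@H](CC(=O)OC(C)(C)C)C=O
A2 | alternative 1 | tert-butyl [6-(tert-butyldimethylsilyloxy)-4-ethenyl-2-hydroxy-4-methyl-3-(prop-1-en-2-yl)cyclohexyl]acetate (five ring centres as in the target) | C=C[C@@]1(C)C[C@@H](O[Si](C)(C)C(C)(C)C)[C@@H](CC(=O)OC(C)(C)C)[C@@H](O)[C@@H]1C(C)=C
A3 | alternative 2 | 4-(tert-butyldimethylsilyloxymethyl)-4-methylcyclohexa-2,5-dien-1-one | CC1(CO[Si](C)(C)C(C)(C)C)C=CC(=O)C=C1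
A4 | alternative 2 | [3-(4-methoxybenzyloxy)prop-1-en-2-yl]magnesium bromide | COc1ccc(COCC(=C)[Mg]Br)cc1
A5 | alternative 2 | 6-hydroxy-5-[3-(4-methoxybenzyloxy)prop-1-en-2-yl]-4-methyl-4-(tert-butyldimethylsilyloxymethyl)cyclohex-2-en-1-one (C1, C5, C6 of the target defined) | CC(C)(C)[Si](C)(C)OC[C@@]1(C)C=CC(=O)[C@@H](O)[C@@H]1C(=C)COCc1ccc(OC)cc1
A6 | alternative 3 | 3-ethenyl-2-{2-[(4-methoxybenzyloxy)methyl]-1,3-dioxolan-2-yl}-3-methylpentanedial (C1, C6 of the target defined) | C=C[C@@]([C@H](C=O)C1(COCc2ccc(OC)cc2)OCCO1)(C)CC=O
A7 | alternative 3 | 1,1-dimethoxy-3-nitropropane | COC(OC)CC[N+](=O)[O-]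
A8 | alternative 3 | 2-(2,2-dimethoxyethyl)-5-ethenyl-4-{2-[(4-methoxybenzyloxy)methyl]-1,3-dioxolan-2-yl}-5-methyl-2-nitrocyclohexane-1,3-diol (C1, C3, C5, C6 of the target defined) | C=C[C@@]1(C)C[C@@H](O)[C@@](CC(OC)OC)([N+](=O)[O-])[C@@H](O)[C@@H]1C1(COCc2ccc(OC)cc2)OCCO1
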